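## Structural features

The target is an eremophilane ester: a trans-fused decalin (ring A = C1–C5 and C10, ring B = C5–C10) whose C3 oxygen carries a (2Z,4S)-4-[(2Z)-hex-2-enoyloxy]hex-2-enoyl chain. Five contiguous stereocentres run C3 (equatorial acyloxy), C4 (equatorial methyl C15), C5 (quaternary, axial methyl C14), C10 (ring-fusion hydrogen) and C9 (equatorial hydroxyl); a sixth sits alone in the side chain. Ring B is an α-hydroxy ketone (C9–OH, C8=O) conjugated with the exocyclic C7 isopropylidene. Fragile points are the two Z-enoates (Z→E isomerisation on carboxyl activation or with base), the α-ketol (C9 epimerisation, ketol shift, oxidation in base), the exocyclic enone (deconjugation) and the need to tell two secondary hydroxyls apart. The real difficulty is quaternary C5, with its methyl cis to the C4 methyl and trans to H10. Every other ring stereocentre carries its substituent equatorially, and C4 and C10 both flank C5, so a C5 carbonyl allows them to be set by equilibration. C5 bears a methyl and the C6 methylene, and C6 is β to the C8 carbonyl; the key step uses this by generating a C5 radical from a C5 exocyclic methylene and closing ring B onto a C6=C7–C8(=O) vinyl ketone.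

## Logic of the disconnections

**31 ⇒ 30 ⇒ 29.** The last bonds made are the C9 O–H bond (from O–Si) and the four C–H bonds of the two Z-alkenes. Z-enoates would not survive carboxyl activation or base, so they are carried as alkynes until after the esterification. This makes 29 a robust diyne. The forward steps must stop at the alkene stage, leave the tetrasubstituted enone alone, and remove the C9 silyl group without base.

**29 ⇒ 22 + 28.** The C3–O acyl bond is cut because it is the only bond joining two independently chiral halves. The core and the side chain then become separate problems. The forward step needs C3–OH free while C9–O stays masked, so the two oxygens must carry different silyl groups from the start (tert-butyldimethylsilyl on C3, triisopropylsilyl on C9).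

**28 ⇒ 27 ⇒ 25 + 26 ⇒ 23.** The cuts are the tert-butyl C–O bond, the inner ester C–O bond and the bond from the alkyne terminus to the carboxyl carbon. This leads back to the two commercial building blocks 23 and 26. The carboxyl carbon must be attached before O-acylation, and the outer ester must be removable by acid alone so that the inner ester survives.

**22 ⇒ 21 ⇒ 19 ⇒ 17.** The C3 O–Si bond is cut first, then the C7=C11 double bond, then the C7–C11 σ-bond (aldol retron of the C8 ketone). Three carbons and a tetrasubstituted alkene are removed, leaving a plain ketone. The forward aldol needs enolisation at C7 and not at the silyloxy-bearing C9.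

**17 ⇒ 14 (key).** The C5–C6 bond is cut: quaternary C5 with methyl and CH2 becomes an exocyclic methylene, and C6 becomes the terminus of a vinyl ketone. Ring B and the only quaternary centre disappear together, and every stereocentre of 14 is a secondary carbon. The forward step needs hydrogen-atom transfer to the methylene only, 6-endo closure, and a trans ring fusion.

**14 ⇒ 12.** The C7–C8 bond (vinyl to acyl carbon) is cut, passing through 13. The labile vinyl ketone is thus made immediately before use from a stable ester. The forward step must add one vinyl group only.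

**12 ⇒ 11.** The C5=C14 bond is cut back to a C5 ketone. The ketone makes C4 and C10 epimerisable and makes the C9–C10 bond an aldol bond. The forward methylenation must work on a hindered ketone without base.

**11 ⇒ 10 ⇒ 9 ⇒ 6 + 7.** The C10–H bond (epimerisation), the C9 O–Si bond and the C9–C10 bond are cut. A carbon electrophile can only enter at C10 trans to the C4 methyl, which is the wrong C10 configuration. The plan therefore takes the anti aldol on that epimer and then inverts C10; this gives the all-equatorial ring and turns anti into the syn C9/C10 relationship of the target. The gain is that no α-chiral β,γ-unsaturated aldehyde is ever needed. The forward steps need an anti-selective, face-selective aldol and an epimerisation without β-elimination.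

**6 ⇒ 5 ⇒ 4 ⇒ 2 ⇒ 1.** The cuts are the C5 carbonyl (from a carbinol), the C3 O–Si bond, the C3–O and C4–H bonds (hydroboration retron) and the carbinol C–H bond (ketone reduction). All absolute configuration then comes from one catalytic asymmetric reduction of the achiral enone 1. The hydroboration must go anti to the existing oxygen, and the two hydroxyls of 4 must be told apart.

## Other disconnections considered

**Alternative 1:** The cut is C9–C10 and C4–C5, which opens both rings to the acyclic aldehyde A1 (2-benzyloxy aldehyde, E trisubstituted alkene, Z silyl enol ether). In the forward step SnCl4 chelates the aldehyde and its α-benzyloxy group; C10 of the alkene attacks C9, and the C5 cation is trapped by C4 of the enol ether to give A2.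
- In favour: two rings, two C–C bonds and four stereocentres (C4, C5, C9, C10) form in one operation. Chair–chair anti addition across the E alkene should give the trans fusion and the cis methyls. On bonds and stereocentres per step this is better than the chosen plan, and on stereospecificity at C5 it is at least its equal.
- Against: the silyl enol ether is by far the stronger nucleophile and can attack the activated aldehyde of a second molecule or lose its silyl group, while the cascade needs the weakest π-bond to react first. All absolute configuration rests on the C8 centre, which is later oxidised away. A2 also has the wrong oxidation pattern (C3 ketone, C8 ether, free C9 hydroxyl), so reduction, protection, debenzylation and oxidation are needed before the isopropylidene.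
- Comparison: in structure A2 reaches the bicycle faster; in mechanism the cationic cascade is more stereospecific but less chemoselective than the radical closure; in step economy the gain in the ring-forming step is largely spent on making A1 and on the later redox corrections.

**Alternative 2:** The cut is C5–C10 and C6–C7, leading to the trienal A3. In the forward step Me2AlCl activates the enal and the intramolecular Diels–Alder reaction gives A4.
- In favour: both rings and the C5/C10 pair come from one concerted step of a well-understood class, with no competition between alkenes, which makes it the equal or better of the chosen plan in reliability of bond formation. C3 and C4 can be set in the open chain by standard acyclic methods, which is better controlled than the ring equilibration used here.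
- Against: the formyl carbon on C6 is not in the target and must be excised. A4 has only a C8=C9 alkene where a 9-hydroxy-8-ketone is needed, and nothing at C7. The β,β-disubstituted dienophile is sluggish, and the endo/exo preference that decides the ring fusion is uncertain.
- Comparison: in structure A4 is further from the target than 17, which already has C8 and C9 at the correct oxidation level; in step economy the alternative is clearly longer after its key step.

**Alternative 3:** The cut is C7–C8, leading to the iodo aldehyde A5. In the forward step CrCl2 with catalytic NiCl2 turns the alkenyl iodide into an alkenylchromium species that adds to the aldehyde to give A6; oxidation of the new carbinol follows.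
- In favour: the isopropylidene and the C8 oxygen arrive with the ring closure, so the aldol and dehydration steps of the chosen plan are saved; here it is better. The organochromium step tolerates silyl ethers, so on functional-group tolerance it is equal.
- Against: it leaves the hard problem untouched. A5 already contains quaternary C5, which would have to be built by a separate alkylation at a fully substituted carbon with uncertain facial control. The tetrasubstituted alkenyl iodide is a slow partner, the α-silyloxy aldehyde can epimerise, and an extra oxidation is needed.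
- Comparison: in structure it removes one ring and no lasting stereocentre; in mechanism the polar closure is reliable; in step economy it is shorter after the closure and longer before it. The chosen plan forms the ring and the quaternary centre in the same step.

Key step: step 10

Remark: eremophilane numbering (C1–C15) is used for the ring atoms of every intermediate.
Remark: a 2-alkylcyclohexane-1,3-dione is almost wholly enolised and is not relied on for a clean enantioselective monoreduction, so ring A is entered from enone 1.
Remark: ethyl glyoxylate 7 is used freshly distilled from its commercial toluene solution.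

## Route

Step 1
Reactants: 1 2-methylcyclohex-2-en-1-one
Product: 2 (R)-2-methylcyclohex-2-en-1-ol
Conditions: (S)-1-methyl-3,3-diphenyltetrahydro-1H,3H-pyrrolo[1,2-c][1,3,2]oxazaborole (10 mol %), BH3·SMe2, THF, −20 °C; MeOH
Reagents that add atoms: none
Why: CBS reduction; the oxazaborolidine–borane complex binds the carbonyl with the α-methylvinyl flank as the large group and delivers hydride to one face, which should give the R carbinol by 1,2-reduction only.

Step 2
Reactants: 2 (R)-2-methylcyclohex-2-en-1-ol
Product: 4 (1R,3R)-2-methylcyclohexane-1,3-diol, via alkylborane 3 (not isolated)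
Conditions: BH3·THF, THF, 0 °C → rt; then NaOH, H2O2, 0 °C → rt
Reagents that add atoms: hydrogen peroxide, OO
Why: Hydroboration–oxidation; boron adds to the less substituted alkene carbon, syn to the new C4–H and anti to the pseudoaxial allylic O–B group, and oxidation retains configuration, so the new carbinol should be R and trans to the old one. In this diol the methyl is cis to one hydroxyl and trans to the other.

Step 3
Reactants: 4 (1R,3R)-2-methylcyclohexane-1,3-diol
Product: 5 (1R,2R,3R)-3-[(tert-butyldimethylsilyl)oxy]-2-methylcyclohexan-1-ol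
Conditions: TBSCl (1.05 equiv), imidazole, CH2Cl2, −20 → 0 °C
Reagents that add atoms: tert-butyldimethylsilyl chloride, CC(C)(C)[Si](C)(C)Cl
Why: Selective monosilylation; in the preferred chair the hydroxyl trans to the methyl is equatorial and the other axial, so the bulky chlorosilane should take the equatorial one. This choice makes C4 a stereocentre with the trans C3/C4 relationship of the target.

Step 4
Reactants: 5 (1R,2R,3R)-3-[(tert-butyldimethylsilyl)oxy]-2-methylcyclohexan-1-ol
Product: 6 (2S,3R)-3-[(tert-butyldimethylsilyl)oxy]-2-methylcyclohexan-1-one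
Conditions: Dess–Martin periodinane, CH2Cl2, rt
Reagents that add atoms: none
Why: Dess–Martin oxidation of the remaining axial alcohol; the near-neutral conditions should leave the β-silyloxy ketone and its already equatorial α-methyl centre untouched.

Step 5
Reactants: 6 (2S,3R)-3-[(tert-butyldimethylsilyl)oxy]-2-methylcyclohexan-1-one; 7 ethyl glyoxylate
Product: 9 ethyl (2S)-2-[(1R,3S,4R)-4-[(tert-butyldimethylsilyl)oxy]-3-methyl-2-oxocyclohexyl]-2-hydroxyacetate, via enol borinate 8 (not isolated)
Conditions: (c-C6H11)2BCl, Et3N, Et2O, −78 → 0 °C; then 7, −78 → −20 °C; MeOH, pH 7 buffer, H2O2, 0 °C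
Reagents that add atoms: none
Why: Boron-mediated aldol addition; the bulky chloroborane enolises the CH2 side to the necessarily E enol borinate, whose chair Zimmerman–Traxler transition state gives the anti aldol. The aldehyde should add axially at C10 from the face opposite the C4 methyl, which sets C9 as S and C10 as the axial epimer that step 7 inverts.

Step 6
Reactants: 9 ethyl (2S)-2-[(1R,3S,4R)-4-[(tert-butyldimethylsilyl)oxy]-3-methyl-2-oxocyclohexyl]-2-hydroxyacetate
Product: 10 ethyl (2S)-2-[(1R,3S,4R)-4-[(tert-butyldimethylsilyl)oxy]-3-methyl-2-oxocyclohexyl]-2-[(triisopropylsilyl)oxy]acetate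
Conditions: TIPSOTf, 2,6-lutidine, CH2Cl2, −78 → 0 °C
Reagents that add atoms: triisopropylsilyl trifluoromethanesulfonate, CC(C)[Si](OS(=O)(=O)C(F)(F)F)(C(C)C)C(C)C
Why: Silylation of a hindered secondary alcohol with a silyl triflate; it blocks retro-aldol cleavage and puts on C9 a bulky group that differs from the one on C3 and is a poor leaving group for the next step.

Step 7
Reactants: 10 ethyl (2S)-2-[(1R,3S,4R)-4-[(tert-butyldimethylsilyl)oxy]-3-methyl-2-oxocyclohexyl]-2-[(triisopropylsilyl)oxy]acetate
Product: 11 ethyl (2S)-2-[(1S,3S,4R)-4-[(tert-butyldimethylsilyl)oxy]-3-methyl-2-oxocyclohexyl]-2-[(triisopropylsilyl)oxy]acetate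
Conditions: DBU (0.3 equiv), toluene, rt
Reagents that add atoms: none
Why: Base-mediated epimerisation through the C5–C10 enolate under thermodynamic control; the bulky side chain should move from axial to equatorial to give the all-equatorial ring. Inverting C10 converts the anti C9/C10 pair into the syn pair of the target.

Step 8
Reactants: 11 ethyl (2S)-2-[(1S,3S,4R)-4-[(tert-butyldimethylsilyl)oxy]-3-methyl-2-oxocyclohexyl]-2-[(triisopropylsilyl)oxy]acetate
Product: 12 ethyl (2S)-2-[(1R,3R,4R)-4-[(tert-butyldimethylsilyl)oxy]-3-methyl-2-methylidenecyclohexyl]-2-[(triisopropylsilyl)oxy]acetate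
Conditions: Zn, CH2Br2, TiCl4, THF/CH2Cl2, 0 °C → rt (reagent pre-formed)
Reagents that add atoms: dibromomethane, BrCBr
Why: Takai–Lombardo methylenation; the non-basic gem-dizinc reagent should methylenate the hindered, enolisable ketone without epimerisation or β-elimination and leave the ester alone.

Step 9
Reactants: 12 ethyl (2S)-2-[(1R,3R,4R)-4-[(tert-butyldimethylsilyl)oxy]-3-methyl-2-methylidenecyclohexyl]-2-[(triisopropylsilyl)oxy]acetate
Product: 14 (1S)-1-[(1R,3R,4R)-4-[(tert-butyldimethylsilyl)oxy]-3-methyl-2-methylidenecyclohexyl]-1-[(triisopropylsilyl)oxy]but-3-en-2-one, via Weinreb amide 13 (not isolated)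
Conditions: Me(MeO)NH·HCl, iPrMgCl, THF, −20 → 0 °C; then CH2=CHMgBr, 0 °C; inverse quench into cold aq. HCl
Reagents that add atoms: vinylmagnesium bromide, C=C[Mg]Br
Why: Weinreb ketone synthesis run in one flask; the magnesium amide converts the ester into the N-methoxy-N-methylamide, whose chelated adduct with the vinyl Grignard reagent collapses only on quench, so a single vinyl group is added. The acidic inverse quench keeps the liberated amine from adding to the enone.

Step 10
Reactants: 14 (1S)-1-[(1R,3R,4R)-4-[(tert-butyldimethylsilyl)oxy]-3-methyl-2-methylidenecyclohexyl]-1-[(triisopropylsilyl)oxy]but-3-en-2-one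
Product: 17 (1S,4aR,5R,6R,8aR)-6-[(tert-butyldimethylsilyl)oxy]-4a,5-dimethyl-1-[(triisopropylsilyl)oxy]octahydronaphthalen-2(1H)-one, via tertiary C5 radical 15 (not isolated), via C7 keto radical 16 (not isolated)
Conditions: Fe(acac)3 (30 mol %), PhSiH3, EtOH/(HOCH2)2, 60 °C, 0.01 M
Reagents that add atoms: none
Why: An iron hydride formed from Fe(acac)3 and PhSiH3 transfers a hydrogen atom to the terminal carbon of the electron-rich 1,1-disubstituted alkene, which makes the C14 methyl and the tertiary C5 radical. This nucleophilic radical adds to C6, the unsubstituted β-carbon of the vinyl ketone, forming the C5–C6 bond; the resulting α-keto radical is reduced by divalent iron and protonated by the solvent. The closest known reaction type is the iron-mediated hydrogen-atom-transfer reductive coupling of unactivated olefins with enones, here run intramolecularly as a Giese-type cyclisation. Ring B closes in the 6-endo-trig mode, preferred over 5-exo because attack at C6 is polarity-matched and gives a carbonyl-stabilised radical, whereas attack at C7 would give a primary radical. The new stereocentre C5 is controlled by a chair-like transition state in which ring A keeps the C3 oxygen, the C4 methyl and the C10 side chain equatorial and the tether reaches C5 equatorially, so the new methyl becomes axial and the fusion trans. The equatorial C9 silyloxy group, set in steps 5 and 7, avoids a 1,3-diaxial contact with that methyl in this transition state. The step needs hydrogen-atom transfer to the exocyclic methylene and not to the enone, which the preference of the hydride for electron-rich alkenes should secure, and cyclisation faster than reduction of the C5 radical, which dilution and the proximity of the acceptor favour. The neutral conditions should spare both silyl ethers and the α-silyloxy ketone.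

Step 11
Reactants: 17 (1S,4aR,5R,6R,8aR)-6-[(tert-butyldimethylsilyl)oxy]-4a,5-dimethyl-1-[(triisopropylsilyl)oxy]octahydronaphthalen-2(1H)-one
Product: 19 (1S,3S,4aR,5R,6R,8aR)-6-[(tert-butyldimethylsilyl)oxy]-3-(2-hydroxypropan-2-yl)-4a,5-dimethyl-1-[(triisopropylsilyl)oxy]octahydronaphthalen-2(1H)-one, via lithium enolate 18 (not isolated)
Conditions: LiN(iPr)2, THF, −78 °C; acetone, −78 °C; AcOH, −78 °C
Reagents that add atoms: acetone, CC(C)=O
Why: Kinetic enolisation followed by aldol addition; the amide base should remove a C7 methylene proton and not the hindered C9 methine next to the silyloxy group. Acetone should enter from the face away from the axial C5 methyl, and the new C7 centre is lost in step 12.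

Step 12
Reactants: 19 (1S,3S,4aR,5R,6R,8aR)-6-[(tert-butyldimethylsilyl)oxy]-3-(2-hydroxypropan-2-yl)-4a,5-dimethyl-1-[(triisopropylsilyl)oxy]octahydronaphthalen-2(1H)-one
Product: 21 (1S,4aR,5R,6R,8aR)-6-[(tert-butyldimethylsilyl)oxy]-4a,5-dimethyl-3-(propan-2-ylidene)-1-[(triisopropylsilyl)oxy]octahydronaphthalen-2(1H)-one, via tertiary mesylate 20 (not isolated)
Conditions: MsCl, Et3N, CH2Cl2, 0 °C; then DBU, rt
Reagents that add atoms: none
Why: Mesylation and E1cB elimination complete the aldol condensation; elimination through the C7 enolate should give the conjugated tetrasubstituted isopropylidene. Any base-induced change at C9 can only favour the equatorial silyloxy group, which has no diaxial contact with C14.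

Step 13
Reactants: 21 (1S,4aR,5R,6R,8aR)-6-[(tert-butyldimethylsilyl)oxy]-4a,5-dimethyl-3-(propan-2-ylidene)-1-[(triisopropylsilyl)oxy]octahydronaphthalen-2(1H)-one
Product: 22 (1S,4aR,5R,6R,8aR)-6-hydroxy-4a,5-dimethyl-3-(propan-2-ylidene)-1-[(triisopropylsilyl)oxy]octahydronaphthalen-2(1H)-one
Conditions: camphor-10-sulfonic acid (0.2 equiv), MeOH/CH2Cl2, 0 °C
Reagents that add atoms: none
Why: Acid-catalysed methanolysis of a silyl ether; the secondary tert-butyldimethylsilyl ether should cleave much faster than the bulkier triisopropylsilyl ether, which is further deactivated by the adjacent carbonyl and the ring-fusion carbon.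

Step 14
Reactants: 23 (S)-pent-1-yn-3-ol
Product: 25 tert-butyl (4S)-4-hydroxyhex-2-ynoate, via dilithio alkynolate 24 (not isolated)
Conditions: n-BuLi (2.05 equiv), THF, −78 °C; Boc2O (1.0 equiv), −78 °C; aq. NH4Cl
Reagents that add atoms: di-tert-butyl dicarbonate, CC(C)(C)OC(=O)OC(=O)OC(C)(C)C
Why: C-acylation of an alkynyllithium; in the dianion the acetylide carbon is far more nucleophilic than the alkoxide and should take the one equivalent of dicarbonate, and the carbinol centre is not touched.

Step 15
Reactants: 25 tert-butyl (4S)-4-hydroxyhex-2-ynoate; 26 hex-2-ynoic acid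
Product: 27 tert-butyl (4S)-4-(hex-2-ynoyloxy)hex-2-ynoate
Conditions: DCC, 4-(dimethylamino)pyridine (5 mol %), CH2Cl2, 0 °C
Reagents that add atoms: none
Why: Steglich esterification with retention at the carbinol; the low temperature and small amount of nucleophilic catalyst should limit base-induced isomerisation of the γ-hydroxy ynoate.

Step 16
Reactants: 27 tert-butyl (4S)-4-(hex-2-ynoyloxy)hex-2-ynoate
Product: 28 (4S)-4-(hex-2-ynoyloxy)hex-2-ynoic acid
Conditions: CF3CO2H/CH2Cl2 (1:4), 0 °C → rt
Reagents that add atoms: none
Why: Acidolysis of the tert-butyl ester with loss of isobutene; the inner ester and the electron-poor alkynes should be stable to acid, so only the outer carboxyl is freed.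

Step 17
Reactants: 22 (1S,4aR,5R,6R,8aR)-6-hydroxy-4a,5-dimethyl-3-(propan-2-ylidene)-1-[(triisopropylsilyl)oxy]octahydronaphthalen-2(1H)-one; 28 (4S)-4-(hex-2-ynoyloxy)hex-2-ynoic acid
Product: 29 (1R,2R,4aR,5S,8aR)-1,8a-dimethyl-6-oxo-7-(propan-2-ylidene)-5-[(triisopropylsilyl)oxy]decahydronaphthalen-2-yl (4S)-4-(hex-2-ynoyloxy)hex-2-ynoate
Conditions: DCC, 4-(dimethylamino)pyridine (10 mol %), CH2Cl2, −10 → 0 °C
Reagents that add atoms: none
Why: Steglich esterification of the equatorial C3 hydroxyl, the only free hydroxyl because C9 is silylated; using the alkynoic acid avoids any Z/E question during activation.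

Step 18
Reactants: 29 (1R,2R,4aR,5S,8aR)-1,8a-dimethyl-6-oxo-7-(propan-2-ylidene)-5-[(triisopropylsilyl)oxy]decahydronaphthalen-2-yl (4S)-4-(hex-2-ynoyloxy)hex-2-ynoate
Product: 30 (1R,2R,4aR,5S,8aR)-1,8a-dimethyl-6-oxo-7-(propan-2-ylidene)-5-[(triisopropylsilyl)oxy]decahydronaphthalen-2-yl (2Z,4S)-4-[(2Z)-hex-2-enoyloxy]hex-2-enoate
Conditions: H2 (1 atm), Pd/CaCO3 poisoned with Pb(OAc)2, quinoline, EtOAc, rt; stopped after 2 equiv H2
Reagents that add atoms: none
Why: Lindlar-type semihydrogenation; syn delivery of hydrogen to each alkyne on the poisoned surface should give both Z-alkenes, and the tetrasubstituted enone is too hindered to be reduced.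

Step 19
Reactants: 30 (1R,2R,4aR,5S,8aR)-1,8a-dimethyl-6-oxo-7-(propan-2-ylidene)-5-[(triisopropylsilyl)oxy]decahydronaphthalen-2-yl (2Z,4S)-4-[(2Z)-hex-2-enoyloxy]hex-2-enoate
Product: 31 (1R,2R,4aR,5S,8aR)-5-hydroxy-1,8a-dimethyl-6-oxo-7-(propan-2-ylidene)decahydronaphthalen-2-yl (2Z,4S)-4-[(2Z)-hex-2-enoyloxy]hex-2-enoate
Conditions: aq. HF (48%), MeCN, 0 °C → rt
Reagents that add atoms: none
Why: Acidic fluoride-mediated desilylation; the non-basic medium should free the C9 hydroxyl without Z→E isomerisation, ester cleavage or epimerisation of the α-ketol.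

## Compound list

1 | 2-methylcyclohex-2-en-1-one | CC1=CCCCC1=O | starting material
2 | (R)-2-methylcyclohex-2-en-1-ol | CC1=CCCC[C@H]1O | intermediate
3 | [(1R,2S,3R)-3-boranyl-2-methylcyclohexyl]oxyborane (drawn as the monomer) | B[C@@H]1CCC[C@@H](OB)[C@H]1C | intermediate
4 | (1R,3R)-2-methylcyclohexane-1,3-diol | O[C@@H]1CCC[C@@H](O)C1C | intermediate
5 | (1R,2R,3R)-3-[(tert-butyldimethylsilyl)oxy]-2-methylcyclohexan-1-ol | CC(C)(C)[Si](C)(C)O[C@@H]1CCC[C@@H](O)[C@H]1C | intermediate
6 | (2S,3R)-3-[(tert-butyldimethylsilyl)oxy]-2-methylcyclohexan-1-one | CC(C)(C)[Si](C)(C)O[C@@H]1CCCC(=O)[C@H]1C | intermediate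
7 | ethyl glyoxylate (ethyl 2-oxoacetate) | CCOC(=O)C=O | starting material
8 | {[(5R,6S)-5-[(tert-butyldimethylsilyl)oxy]-6-methylcyclohex-1-en-1-yl]oxy}dicyclohexylborane | CC(C)(C)[Si](C)(C)O[C@@H]1CCC=C(OB(C2CCCCC2)C2CCCCC2)[C@H]1C | intermediate
9 | ethyl (2S)-2-[(1R,3S,4R)-4-[(tert-butyldimethylsilyl)oxy]-3-methyl-2-oxocyclohexyl]-2-hydroxyacetate | CC(C)(C)[Si](C)(C)O[C@@H]1CC[C@H]([C@H](O)C(=O)OCC)C(=O)[C@H]1C | intermediate
10 | ethyl (2S)-2-[(1R,3S,4R)-4-[(tert-butyldimethylsilyl)oxy]-3-methyl-2-oxocyclohexyl]-2-[(triisopropylsilyl)oxy]acetate | CC(C)(C)[Si](C)(C)O[C@@H]1CC[C@H]([C@H](O[Si](C(C)C)(C(C)C)C(C)C)C(=O)OCC)C(=O)[C@H]1C | intermediate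
11 | ethyl (2S)-2-[(1S,3S,4R)-4-[(tert-butyldimethylsilyl)oxy]-3-methyl-2-oxocyclohexyl]-2-[(triisopropylsilyl)oxy]acetate | CC(C)(C)[Si](C)(C)O[C@@H]1CC[C@@H]([C@H](O[Si](C(C)C)(C(C)C)C(C)C)C(=O)OCC)C(=O)[C@H]1C | intermediate
12 | ethyl (2S)-2-[(1R,3R,4R)-4-[(tert-butyldimethylsilyl)oxy]-3-methyl-2-methylidenecyclohexyl]-2-[(triisopropylsilyl)oxy]acetate | CC(C)(C)[Si](C)(C)O[C@@H]1CC[C@@H]([C@H](O[Si](C(C)C)(C(C)C)C(C)C)C(=O)OCC)C(=C)[C@H]1C | intermediate
13 | (2S)-2-[(1R,3R,4R)-4-[(tert-butyldimethylsilyl)oxy]-3-methyl-2-methylidenecyclohexyl]-N-methoxy-N-methyl-2-[(triisopropylsilyl)oxy]acetamide | CC(C)(C)[Si](C)(C)O[C@@H]1CC[C@@H]([C@H](O[Si](C(C)C)(C(C)C)C(C)C)C(=O)N(C)OC)C(=C)[C@H]1C | intermediate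
14 | (1S)-1-[(1R,3R,4R)-4-[(tert-butyldimethylsilyl)oxy]-3-methyl-2-methylidenecyclohexyl]-1-[(triisopropylsilyl)oxy]but-3-en-2-one | CC(C)(C)[Si](C)(C)O[C@@H]1CC[C@@H]([C@H](O[Si](C(C)C)(C(C)C)C(C)C)C(=O)C=C)C(=C)[C@H]1C | intermediate
15 | C5-centred tertiary radical formed from 14 by hydrogen-atom addition at C14 | CC(C)(C)[Si](C)(C)O[C@@H]1CC[C@@H]([C@H](O[Si](C(C)C)(C(C)C)C(C)C)C(=O)C=C)[C](C)[C@H]1C | intermediate
16 | C7-centred α-keto radical of the closed trans-decalin | CC(C)(C)[Si](C)(C)O[C@@H]1CC[C@H]2[C@H](O[Si](C(C)C)(C(C)C)C(C)C)C(=O)[CH]C[C@]2(C)[C@H]1C | intermediate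
17 | (1S,4aR,5R,6R,8aR)-6-[(tert-butyldimethylsilyl)oxy]-4a,5-dimethyl-1-[(triisopropylsilyl)oxy]octahydronaphthalen-2(1H)-one (trans-decalin-8-one in eremophilane numbering) | CC(C)(C)[Si](C)(C)O[C@@H]1CC[C@H]2[C@H](O[Si](C(C)C)(C(C)C)C(C)C)C(=O)CC[C@]2(C)[C@H]1C | intermediate
18 | lithium C7=C8 enolate of 17 | CC(C)(C)[Si](C)(C)O[C@@H]1CC[C@H]2[C@H](O[Si](C(C)C)(C(C)C)C(C)C)C(O[Li])=CC[C@]2(C)[C@H]1C | intermediate
19 | (1S,3S,4aR,5R,6R,8aR)-6-[(tert-butyldimethylsilyl)oxy]-3-(2-hydroxypropan-2-yl)-4a,5-dimethyl-1-[(triisopropylsilyl)oxy]octahydronaphthalen-2(1H)-one | CC(C)(C)[Si](C)(C)O[C@@H]1CC[C@H]2[C@H](O[Si](C(C)C)(C(C)C)C(C)C)C(=O)[C@H](C(C)(C)O)C[C@]2(C)[C@H]1C | intermediate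
20 | methanesulfonate of the tertiary alcohol 19 | CC(C)(C)[Si](C)(C)O[C@@H]1CC[C@H]2[C@H](O[Si](C(C)C)(C(C)C)C(C)C)C(=O)[C@H](C(C)(C)OS(C)(=O)=O)C[C@]2(C)[C@H]1C | intermediate
21 | (1S,4aR,5R,6R,8aR)-6-[(tert-butyldimethylsilyl)oxy]-4a,5-dimethyl-3-(propan-2-ylidene)-1-[(triisopropylsilyl)oxy]octahydronaphthalen-2(1H)-one | CC(C)(C)[Si](C)(C)O[C@@H]1CC[C@H]2[C@H](O[Si](C(C)C)(C(C)C)C(C)C)C(=O)C(=C(C)C)C[C@]2(C)[C@H]1C | intermediate
22 | (1S,4aR,5R,6R,8aR)-6-hydroxy-4a,5-dimethyl-3-(propan-2-ylidene)-1-[(triisopropylsilyl)oxy]octahydronaphthalen-2(1H)-one | O[C@@H]1CC[C@H]2[C@H](O[Si](C(C)C)(C(C)C)C(C)C)C(=O)C(=C(C)C)C[C@]2(C)[C@H]1C | intermediate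
23 | (S)-pent-1-yn-3-ol | CC[C@H](O)C#C | starting material
24 | dilithio derivative of 23 (lithium alkoxide and lithium acetylide) | CC[C@H](O[Li])C#C[Li] | intermediate
25 | tert-butyl (4S)-4-hydroxyhex-2-ynoate | CC[C@H](O)C#CC(=O)OC(C)(C)C | intermediate
26 | hex-2-ynoic acid | CCCC#CC(=O)O | starting material
27 | tert-butyl (4S)-4-(hex-2-ynoyloxy)hex-2-ynoate | CCCC#CC(=O)O[C@@H](CC)C#CC(=O)OC(C)(C)C | intermediate
28 | (4S)-4-(hex-2-ynoyloxy)hex-2-ynoic acid | CCCC#CC(=O)O[C@@H](CC)C#CC(=O)O | intermediate
29 | (1R,2R,4aR,5S,8aR)-1,8a-dimethyl-6-oxo-7-(propan-2-ylidene)-5-[(triisopropylsilyl)oxy]decahydronaphthalen-2-yl (4S)-4-(hex-2-ynoyloxy)hex-2-ynoate | CCCC#CC(=O)O[C@@H](CC)C#CC(=O)O[C@@H]1CC[C@H]2[C@H](O[Si](C(C)C)(C(C)C)C(C)C)C(=O)C(=C(C)C)C[C@]2(C)[C@H]1C | intermediate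
30 | (1R,2R,4aR,5S,8aR)-1,8a-dimethyl-6-oxo-7-(propan-2-ylidene)-5-[(triisopropylsilyl)oxy]decahydronaphthalen-2-yl (2Z,4S)-4-[(2Z)-hex-2-enoyloxy]hex-2-enoate | CCC/C=C\C(=O)O[C@H](/C=C\C(=O)O[C@@H]1CC[C@H]2[C@H](O[Si](C(C)C)(C(C)C)C(C)C)C(=O)C(=C(C)C)C[C@]2(C)[C@H]1C)CC | intermediate
31 | (1R,2R,4aR,5S,8aR)-5-hydroxy-1,8a-dimethyl-6-oxo-7-(propan-2-ylidene)decahydronaphthalen-2-yl (2Z,4S)-4-[(2Z)-hex-2-enoyloxy]hex-2-enoate (CNP0170141.1) | CCC/C=C\C(=O)O[C@H](/C=C\C(=O)O[C@@H]1CC[C@H]2[C@H](O)C(=O)C(=C(C)C)C[C@]2(C)[C@H]1C)CC | target

## Step count and least certain steps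

Total step count: 19. Longest linear sequence: 16 (steps 1–13 and 17–19); the side-chain acid takes steps 14–16.

**Step 10 (key step).** The likeliest failures are closure through the axial face of the C5 radical (cis fusion), reduction of the radical by a second hydrogen-atom transfer before it cyclises, migration of the exocyclic alkene into the ring by reversible hydrogen-atom transfer, and oligomerisation of the vinyl ketone. All follow from the cyclisation being slower than expected at a hindered tertiary centre. The fallback forms the C5–C6 bond intermolecularly and closes ring B by a polar reaction. It sets out from 12: the same Fe(acac)3/PhSiH3 coupling with methyl acrylate should give the C5-quaternary diester F1. Dieckmann condensation with KOtBu, in which the C7 carbanion attacks the ethyl ester and the acidic product drives the equilibrium, should give the β-keto ester F2. Dealkoxycarbonylation with LiCl in wet DMSO (Krapcho) comes back to the route at 17. The facial course of the intermolecular addition at C5 is less predictable than that of the tethered closure.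

**Step 7.** The C10 enolate may expel the C9 silyloxy group (E1cB) instead of being reprotonated, and prolonged base may erode C4. The fallback lowers the leaving-group ability at C9 during the epimerisation. It sets out from 9: 4-methoxybenzyl trichloroacetimidate with catalytic camphor-10-sulfonic acid gives the ether F3, DBU epimerises C10 to give F4, DDQ in buffered wet CH2Cl2 frees the alcohol F5, and TIPSOTf with 2,6-lutidine comes back to the route at 11.

**Step 3.** Discrimination between the equatorial and the axial hydroxyl may be incomplete, giving silylation at the wrong oxygen or at both; because the two carbinols are configurationally alike, this would install the cis C3/C4 relationship. The fallback differentiates the oxygens in time instead of by rate. It sets out from 2: NaH and 4-methoxybenzyl chloride give the ether F6, hydroboration–oxidation gives the alcohol F7, TBSCl with imidazole gives the silyl ether F8, and DDQ comes back to the route at 5.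

**Step 14.** The lithium alkoxide may compete for the dicarbonate (carbonate formation), and the product may isomerise under the basic conditions. The fallback masks the hydroxyl first. It sets out from 23: TBSCl with imidazole gives the silyl ether F9, n-BuLi then Boc2O gives the silyl ynoate F10, and HF·pyridine comes back to the route at 25.

**Step 18.** Over-reduction of a Z-enoate, incomplete reduction of the second alkyne, and Z→E isomerisation on the catalyst are all harder to control and to correct on the full molecule. The fallback moves the reduction to the small fragment. It sets out from 27: the same poisoned-palladium semihydrogenation gives the Z,Z diester F11, CF3CO2H gives the Z,Z acid F12, and a Yamaguchi esterification with 22 (2,4,6-trichlorobenzoyl chloride, Et3N, then a little 4-(dimethylamino)pyridine at low temperature) comes back to the route at 30. This is the second choice because activating a Z-enoic acid risks isomerisation.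

## Further compounds

F1 | step 10 | ethyl (2S)-2-[(1R,2R,3R,4R)-4-[(tert-butyldimethylsilyl)oxy]-2-(3-methoxy-3-oxopropyl)-2,3-dimethylcyclohexyl]-2-[(triisopropylsilyl)oxy]acetate | CC(C)(C)[Si](C)(C)O[C@@H]1CC[C@@H]([C@H](O[Si](C(C)C)(C(C)C)C(C)C)C(=O)OCC)[C@](C)(CCC(=O)OC)[C@H]1C
F2 | step 10 | methyl (1S,3R,4aR,5R,6R,8aR)-6-[(tert-butyldimethylsilyl)oxy]-4a,5-dimethyl-2-oxo-1-[(triisopropylsilyl)oxy]decahydronaphthalene-3-carboxylate (drawn as the keto form) | CC(C)(C)[Si](C)(C)O[C@@H]1CC[C@H]2[C@H](O[Si](C(C)C)(C(C)C)C(C)C)C(=O)[C@H](C(=O)OC)C[C@]2(C)[C@H]1C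
F3 | step 7 | ethyl (2S)-2-[(1R,3S,4R)-4-[(tert-butyldimethylsilyl)oxy]-3-methyl-2-oxocyclohexyl]-2-[(4-methoxyphenyl)methoxy]acetate | CC(C)(C)[Si](C)(C)O[C@@H]1CC[C@H]([C@H](OCc2ccc(OC)cc2)C(=O)OCC)C(=O)[C@H]1C
F4 | step 7 | ethyl (2S)-2-[(1S,3S,4R)-4-[(tert-butyldimethylsilyl)oxy]-3-methyl-2-oxocyclohexyl]-2-[(4-methoxyphenyl)methoxy]acetate | CC(C)(C)[Si](C)(C)O[C@@H]1CC[C@@H]([C@H](OCc2ccc(OC)cc2)C(=O)OCC)C(=O)[C@H]1C
F5 | step 7 | ethyl (2S)-2-[(1S,3S,4R)-4-[(tert-butyldimethylsilyl)oxy]-3-methyl-2-oxocyclohexyl]-2-hydroxyacetate | CC(C)(C)[Si](C)(C)O[C@@H]1CC[C@@H]([C@H](O)C(=O)OCC)C(=O)[C@H]1C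
F6 | step 3 | 1-methoxy-4-({[(1R)-2-methylcyclohex-2-en-1-yl]oxy}methyl)benzene | COc1ccc(CO[C@@H]2CCCC=C2C)cc1
F7 | step 3 | (1R,2S,3R)-3-[(4-methoxyphenyl)methoxy]-2-methylcyclohexan-1-ol | O[C@@H]1CCC[C@@H](OCc2ccc(OC)cc2)[C@H]1C
F8 | step 3 | tert-butyl({(1R,2R,3R)-3-[(4-methoxyphenyl)methoxy]-2-methylcyclohexyl}oxy)dimethylsilane | CC(C)(C)[Si](C)(C)O[C@@H]1CCC[C@@H](OCc2ccc(OC)cc2)[C@H]1C
F9 | step 14 | tert-butyldimethyl{[(3S)-pent-1-yn-3-yl]oxy}silane | CC[C@H](O[Si](C)(C)C(C)(C)C)C#C
F10 | step 14 | tert-butyl (4S)-4-[(tert-butyldimethylsilyl)oxy]hex-2-ynoate | CC[C@H](O[Si](C)(C)C(C)(C)C)C#CC(=O)OC(C)(C)C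
F11 | step 18 | tert-butyl (2Z,4S)-4-[(2Z)-hex-2-enoyloxy]hex-2-enoate | CCC/C=C\C(=O)O[C@H](/C=C\C(=O)OC(C)(C)C)CC
F12 | step 18 | (2Z,4S)-4-[(2Z)-hex-2-enoyloxy]hex-2-enoic acid | CCC/C=C\C(=O)O[C@H](/C=C\C(=O)O)CC
A1 | alternative 1 | (2S,5E,9Z)-2-(benzyloxy)-9-[(tert-butyldimethylsilyl)oxy]-5-methylundeca-5,9-dienal | O=C[C@@H](OCc1ccccc1)CC/C(C)=C/CC/C(O[Si](C)(C)C(C)(C)C)=C/C
A2 | alternative 1 | trans-fused 8-benzyloxy-9-hydroxy-4,5-dimethyldecalin-3-one (eremophilane numbering) | O=C1CC[C@H]2[C@H](O)[C@@H](OCc3ccccc3)CC[C@]2(C)[C@H]1C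
A3 | alternative 2 | (2E,4R,5R,8E)-5-[(tert-butyldimethylsilyl)oxy]-3,4-dimethylundeca-2,8,10-trienal | O=C/C=C(\C)[C@@H](C)[C@H](O[Si](C)(C)C(C)(C)C)CC/C=C/C=C
A4 | alternative 2 | trans-fused 6-formyl-3-[(tert-butyldimethylsilyl)oxy]-4,5-dimethyloctal-8-ene (eremophilane numbering) | CC(C)(C)[Si](C)(C)O[C@@H]1CC[C@H]2C=CC[C@@H](C=O)[C@]2(C)[C@H]1C
A5 | alternative 3 | ring A aldehyde with C9 silyloxy, C8 formyl and a 2-iodo-3-methylbut-2-enyl group on quaternary C5 (eremophilane numbering) | CC(C)(C)[Si](C)(C)O[C@@H]1CC[C@@H]([C@H](O[Si](C)(C)C(C)(C)C)C=O)[C@](C)(CC(I)=C(C)C)[C@H]1C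
A6 | alternative 3 | trans-fused 3,9-bis[(tert-butyldimethylsilyl)oxy]-8-hydroxyeremophil-7(11)-ene | CC(C)(C)[Si](C)(C)O[C@@H]1CC[C@H]2[C@H](O[Si](C)(C)C(C)(C)C)[C@H](O)C(=C(C)C)C[C@]2(C)[C@H]1C
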